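At early times the first end groups are shared among second end groups, one-sided end groups and protic impurity.

| setting | noon | summer |
|---|---|---|
| first end groups | 28 mM | 28 mM |
| second end groups | 26.6 mM | 26.6 mM |
| one-sided end groups | 1.40 mM | 1.00 mM |
| protic impurity | 8.40 mM | 8.40 mM |
| time | 25 min | 25 min |

    first end groups + second end groups → links (k1 = 0.441 L mol⁻¹ s⁻¹)
    first end groups + one-sided end groups → capped ends (k2 = 3.01 L mol⁻¹ s⁻¹)
    first end groups + protic impurity → quenched substrate (k3 = 0.551 L mol⁻¹ s⁻¹)
    links → over-reaction product (k4 = 1.41 × 10⁻⁵ s⁻¹)

- which of the two ends with the longer chains by the average number of monomer units in a chain (unreacted monomers counted as chains of one) ("neither" if they lie within 10 %) (noon / summer / neither)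
- average number of monomer units in a chain (unreacted monomers counted as chains of one) at the end, noon
- average number of monomer units in a chain (unreacted monomers counted as chains of one) at the end, summer

- each monomer carries two end groups and one-sided end groups one, which caps an end: a chain counts once for every two ends that are left, dead ends included; the units are half of the end groups of the two monomers charged
- a link that another step uses up counts as cut, two dead ends; so do two ends of one kind that react with each other
- run time (noon): 25 min

My first estimate for noon used the starting rates. They gave protic impurity a share, against second end groups, of 28.3 %, and after capping that meant an estimated 7.53 mM quenched. But that share belongs to the start. The selectivity factor s, the constant of quenching over that of linking, 1.25, is above one, so impurity falls faster in proportion to its own charge than second end groups do: if a fraction x of second end groups is left, x to the power s of impurity is left.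

The balance of first end groups then gives x. At noon, second end groups, one-sided end groups and impurity together exceed them by 8.40 mM, and once first and one-sided end groups are dropped from the count, that excess equals what remains of second end groups and impurity. Treating both alike gives x = 0.240. Correcting for the impurity term gives 0.263, then 0.256. One-sided end groups fall as x to the power 6.83, so nearly all become capped ends.

Each diverted first end leaves a dead end and a free second end. Chains therefore number D, the first ends turned into capped ends or quenched substrate, less 0.700 mM, plus cut links. At noon I reckoned D at 8.27 mM. Was it right to drop first end groups from the balance? Their half-life against the remaining second end groups and impurity, 3.00 min, is shorter than the run. Were cuts negligible? About 2.12 % of links, or 0.417 mM, is small but counted. That gave 7.98 mM of chains and a noon length of 3.42. For summer the same steps gave D = 7.95 mM and a length of 3.56, a gap of 3.99 %, less than the margin.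

The forecast gave 3.43 for noon, 3.57 for summer and neither, since “the two averages differ by only about 4%, inside the 10% band”.

The simulation gave 3.43 for noon, 3.57 for summer, and neither. I used s on the summer flask with 5.0 mM of protic impurity. Its excess was 4.60 mM, and x came to 0.154. So I reckoned D at 5.52 mM and the length at 5.16. The simulated flask stood at 5.06, with 16 % of its second end groups still free.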